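**Plan** (target numbering: C1 = C(CH3)2, C2 and C4 = CHCl, C3 = alkylidene carbon, C5 = CH2, C6 = CHBr)
1. Retrosynthesis: cut the primary C–Br bond (allylic alcohol), then C4–Cl (C4–O, inversion), then in one event the ring bond C1–C6 together with C2–Cl; the open chain is cut at C2–C3 (Suzuki), at C3–CH(exocyclic) (Claisen) and at C4–C5 (aldol).
2. Forward: aldol, Claisen, (Z)-enol triflate and Suzuki coupling join an acyclic dienoate ending in CHBr2; the only ring, the cyclohexane, is closed in step 8.
3. Enabling feature: the 5-methylhexa-2,4-dienoate unit O=C–CH=C3–C2H=C1(CH3)2, whose C3 carries the chain C4–C5–C6HBr2; C1 lies six atoms from the radical carbon, and the allyl radical over C2, C3 and the exocyclic CH takes chlorine back at C2.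
4. Stereochemistry: the C4 carbinol comes from a catalyst-controlled aldol; it sets C6 (chair, 1,3-cis) and, through the ring, the axial C2–Cl; C4–O is then replaced by Cl with inversion; the alkene geometry comes from the (Z)-enol triflate.

Key step: step 8

Assumption: the (S)-diarylprolinol is taken to give the 2R aldol (Re-face attack on the glyoxylate, as in proline-type hydrogen-bonded enamine transition states); if the sense is the reverse, the (R)-catalyst is used and nothing else changes.

Step 1
Reactants: 1 ethyl glyoxylate; 2 acetaldehyde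
Product: 4 ethyl (2R)-4,4-diethoxy-2-hydroxybutanoate, via ethyl (2R)-2-hydroxy-4-oxobutanoate 3 (not isolated)
Conditions: (S)-α,α-bis[3,5-bis(trifluoromethyl)phenyl]pyrrolidin-2-ylmethanol (10 mol%), MeCN, H2O (3 equiv), rt; then HC(OEt)3, p-TsOH (cat.), EtOH, rt
Reagents that add atoms: triethyl orthoformate, CCOC(OCC)OCC
Why: Diarylprolinol-catalysed enamine cross-aldol reaction of acetaldehyde with the non-enolisable, highly electrophilic glyoxylate, in which the catalyst hydroxyl hydrogen-bonds the acceptor and directs attack to its Re face to set the 2R carbinol, followed by acid-catalysed acetalisation that masks the labile β-hydroxy aldehyde in the same flask.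

Step 2
Reactants: 4 ethyl (2R)-4,4-diethoxy-2-hydroxybutanoate
Product: 5 ethyl (2R)-2-{[tert-butyl(dimethyl)silyl]oxy}-4,4-diethoxybutanoate
Conditions: TBSCl, imidazole, DMF, rt
Reagents that add atoms: tert-butyl(chloro)dimethylsilane, CC(C)(C)[Si](C)(C)Cl
Why: Imidazole-promoted silylation of a secondary alcohol, which leaves the stereocentre untouched.

Step 3
Reactants: 5 ethyl (2R)-2-{[tert-butyl(dimethyl)silyl]oxy}-4,4-diethoxybutanoate; 6 ethyl acetate
Product: 8 ethyl (4R)-4-{[tert-butyl(dimethyl)silyl]oxy}-6,6-diethoxy-3-oxohexanoate, via lithium enolate of ethyl acetate 7 (not isolated)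
Conditions: LiN(i-Pr)2 (2.6 equiv), 6 (2.6 equiv), THF, −78 °C; then 5, −78 to −40 °C; aq. NH4Cl
Reagents that add atoms: none
Why: Crossed Claisen condensation in which the ester enolate adds to the more electrophilic α-silyloxy ester at low temperature, while immediate deprotonation of the β-keto ester by the second equivalent drives the reaction and keeps the neighbouring stereocentre from enolising.

Step 4
Reactants: 8 ethyl (4R)-4-{[tert-butyl(dimethyl)silyl]oxy}-6,6-diethoxy-3-oxohexanoate
Product: 9 ethyl (2Z,4R)-4-{[tert-butyl(dimethyl)silyl]oxy}-6,6-diethoxy-3-{[(trifluoromethyl)sulfonyl]oxy}hex-2-enoate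
Conditions: (CF3SO2)2O, saturated aq. LiOH, toluene, 5 °C
Reagents that add atoms: trifluoromethanesulfonic anhydride, O=S(=O)(OS(=O)(=O)C(F)(F)F)C(F)(F)F
Why: Stereoselective enol triflation of a β-keto ester under aqueous LiOH conditions, where the lithium-chelated Z enolate is trapped on oxygen so that the triflate ends up cis to the ester.

Step 5
Reactants: 9 ethyl (2Z,4R)-4-{[tert-butyl(dimethyl)silyl]oxy}-6,6-diethoxy-3-{[(trifluoromethyl)sulfonyl]oxy}hex-2-enoate; 10 4,4,5,5-tetramethyl-2-(2-methylprop-1-en-1-yl)-1,3,2-dioxaborolane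
Product: 11 ethyl (2E)-3-[(1R)-1-{[tert-butyl(dimethyl)silyl]oxy}-3,3-diethoxypropyl]-5-methylhexa-2,4-dienoate
Conditions: Pd(PPh3)4 (5 mol%), K3PO4, 1,4-dioxane/H2O, 60 °C
Reagents that add atoms: none
Why: Suzuki–Miyaura coupling of an electron-poor alkenyl triflate, which proceeds with retention of alkene geometry and so places the 2-methylprop-1-enyl group cis to the ester (the descriptor changes from Z to E only through the priority rules).

Step 6
Reactants: 11 ethyl (2E)-3-[(1R)-1-{[tert-butyl(dimethyl)silyl]oxy}-3,3-diethoxypropyl]-5-methylhexa-2,4-dienoate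
Product: 12 ethyl (2E)-3-[(1R)-1-{[tert-butyl(dimethyl)silyl]oxy}-3-oxopropyl]-5-methylhexa-2,4-dienoate
Conditions: pyridinium p-toluenesulfonate (0.3 equiv), THF/H2O (4:1), 45 °C
Reagents that add atoms: water, O
Why: Mild acid-catalysed acetal hydrolysis, under which the secondary silyl ether and the dienoate should persist.

Step 7
Reactants: 12 ethyl (2E)-3-[(1R)-1-{[tert-butyl(dimethyl)silyl]oxy}-3-oxopropyl]-5-methylhexa-2,4-dienoate
Product: 13 ethyl (2E)-3-[(1R)-3,3-dibromo-1-{[tert-butyl(dimethyl)silyl]oxy}propyl]-5-methylhexa-2,4-dienoate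
Conditions: P(OPh)3, Br2, CH2Cl2, −78 °C; then Et3N, 12, −78 to 0 °C
Reagents that add atoms: bromine, BrBr
Why: Deoxygenative geminal dibromination of an enolisable aldehyde with the preformed triphenyl phosphite–bromine adduct (an Appel-type oxyphosphonium pathway), run cold and buffered with Et3N so that the diene and the silyl ether are spared.

Step 8
Reactants: 13 ethyl (2E)-3-[(1R)-3,3-dibromo-1-{[tert-butyl(dimethyl)silyl]oxy}propyl]-5-methylhexa-2,4-dienoate
Product: 14 ethyl (2Z)-2-[(2S,4S,6R)-4-bromo-6-{[tert-butyl(dimethyl)silyl]oxy}-2-chloro-3,3-dimethylcyclohexylidene]acetate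
Conditions: CuCl (0.3 equiv), tris(2-pyridylmethyl)amine (TPMA, 0.33 equiv), Bu4NCl (3 equiv), degassed MeCN (0.02 M), 70 °C
Reagents that add atoms: tetrabutylammonium chloride, [Cl-].CCCC[N+](CCCC)(CCCC)CCCC; CuCl, [Cu+].[Cl-]
Why: Proposed new method: monovalent copper (CuCl·TPMA) abstracts one bromine atom from the CHBr2 group, the α-bromoalkyl radical adds to the C(CH3)2 terminus of the dienoate, and the ester-conjugated allyl radical so formed takes a chlorine atom from the chloride-loaded divalent copper complex at its ring end, which regenerates monovalent copper. The closest known reaction types are the copper-catalysed atom-transfer radical cyclisation (Kharasch type) and the bromide-to-chloride halogen exchange known from atom-transfer radical polymerisation; the new elements are a geminal dibromide as initiator, attack on a fully substituted diene terminus and chlorine return at the vinylogous position. The cyclohexane closes in the 6-endo-trig mode, since attack on the terminus keeps the diene planar and gives a delocalised radical, whereas 5-exo attack on the internal diene carbon would twist the diene out of conjugation and give a localised tertiary radical. The CHBr centre (4S) is set by the silyloxy-bearing carbon through a chair transition state with Br and OTBS both equatorial (1,3-cis), and the CHCl centre (2S) by axial chlorine delivery anti to the axial methyl, which also relieves allylic 1,3-strain with the cis ester. The step needs halogen selectivity (Br on the neopentyl carbon, Cl on the allylic carbon) and site selectivity (γ rather than α to the ester); both should be secured because monovalent copper keeps reactivating any allylic bromide or α-chloro ester while excess chloride funnels the material to the stronger, conjugated γ-C–Cl bond, the unactivated secondary C–Br bond staying inert, and the alkene geometry of 13 carries over unchanged into the exocyclic double bond.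

Step 9
Reactants: 14 ethyl (2Z)-2-[(2S,4S,6R)-4-bromo-6-{[tert-butyl(dimethyl)silyl]oxy}-2-chloro-3,3-dimethylcyclohexylidene]acetate
Product: 15 ethyl (2Z)-2-[(2S,4S,6R)-4-bromo-2-chloro-6-hydroxy-3,3-dimethylcyclohexylidene]acetate
Conditions: HF·pyridine, pyridine, THF, 0 °C to rt
Reagents that add atoms: none
Why: Fluoride-mediated cleavage of the silyl ether under buffered, weakly acidic conditions that should not disturb the allylic chloride, the alkyl bromide or the ester.

Step 10
Reactants: 15 ethyl (2Z)-2-[(2S,4S,6R)-4-bromo-2-chloro-6-hydroxy-3,3-dimethylcyclohexylidene]acetate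
Product: 16 ethyl (2Z)-2-[(2S,4S,6S)-4-bromo-2,6-dichloro-3,3-dimethylcyclohexylidene]acetate
Conditions: PPh3, N-chlorosuccinimide, THF, 0 °C (reagent preformed); then 15, 0 °C to rt
Reagents that add atoms: N-chlorosuccinimide, O=C1CCC(=O)N1Cl
Why: Appel-type chlorination through an alkoxyphosphonium ion, whose SN2 displacement by chloride at the allylic ring carbon inverts the carbinol and gives the 6S chloride cis to the first chlorine, while the electron-poor alkene disfavours ionisation and SN2' attack.

Step 11
Reactants: 16 ethyl (2Z)-2-[(2S,4S,6S)-4-bromo-2,6-dichloro-3,3-dimethylcyclohexylidene]acetate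
Product: 17 (2Z)-2-[(2S,4S,6S)-4-bromo-2,6-dichloro-3,3-dimethylcyclohexylidene]ethan-1-ol
Conditions: i-Bu2AlH (2.2 equiv), CH2Cl2, −78 °C; aq. potassium sodium tartrate
Reagents that add atoms: none
Why: Low-temperature i-Bu2AlH 1,2-reduction of an α,β-unsaturated ester to the allylic alcohol, a reduction that γ-halo enoates tolerate.

Step 12
Reactants: 17 (2Z)-2-[(2S,4S,6S)-4-bromo-2,6-dichloro-3,3-dimethylcyclohexylidene]ethan-1-ol
Product: 18 (2S,3Z,4S,6S)-6-bromo-3-(2-bromoethylidene)-2,4-dichloro-1,1-dimethylcyclohexane
Conditions: CBr4 (1.2 equiv), PPh3 (1.2 equiv), CH2Cl2, −20 to 0 °C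
Reagents that add atoms: carbon tetrabromide, BrC(Br)(Br)Br
Why: Appel bromination of a primary allylic alcohol, an SN2 process without allylic transposition, run cold and with only a slight excess of reagent so that bromide should not exchange with the secondary allylic chlorides.

**Compound list**
1 | ethyl glyoxylate | O=CC(=O)OCC | starting material
2 | acetaldehyde | CC=O | starting material
3 | ethyl (2R)-2-hydroxy-4-oxobutanoate | CCOC(=O)[C@H](O)CC=O | intermediate
4 | ethyl (2R)-4,4-diethoxy-2-hydroxybutanoate | CCOC(=O)[C@H](O)CC(OCC)OCC | intermediate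
5 | ethyl (2R)-2-{[tert-butyl(dimethyl)silyl]oxy}-4,4-diethoxybutanoate | CCOC(=O)[C@H](O[Si](C)(C)C(C)(C)C)CC(OCC)OCC | intermediate
6 | ethyl acetate | CCOC(C)=O | starting material
7 | lithium enolate of ethyl acetate (lithium 1-ethoxyethen-1-olate) | [Li+].[O-]C(=C)OCC | intermediate
8 | ethyl (4R)-4-{[tert-butyl(dimethyl)silyl]oxy}-6,6-diethoxy-3-oxohexanoate | CCOC(=O)CC(=O)[C@H](O[Si](C)(C)C(C)(C)C)CC(OCC)OCC | intermediate
9 | ethyl (2Z,4R)-4-{[tert-butyl(dimethyl)silyl]oxy}-6,6-diethoxy-3-{[(trifluoromethyl)sulfonyl]oxy}hex-2-enoate | CCOC(=O)/C=C(\OS(=O)(=O)C(F)(F)F)[C@H](O[Si](C)(C)C(C)(C)C)CC(OCC)OCC | intermediate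
10 | 4,4,5,5-tetramethyl-2-(2-methylprop-1-en-1-yl)-1,3,2-dioxaborolane | CC(C)=CB1OC(C)(C)C(C)(C)O1 | starting material
11 | ethyl (2E)-3-[(1R)-1-{[tert-butyl(dimethyl)silyl]oxy}-3,3-diethoxypropyl]-5-methylhexa-2,4-dienoate | CCOC(=O)/C=C(\C=C(C)C)[C@H](O[Si](C)(C)C(C)(C)C)CC(OCC)OCC | intermediate
12 | ethyl (2E)-3-[(1R)-1-{[tert-butyl(dimethyl)silyl]oxy}-3-oxopropyl]-5-methylhexa-2,4-dienoate | CCOC(=O)/C=C(\C=C(C)C)[C@H](O[Si](C)(C)C(C)(C)C)CC=O | intermediate
13 | ethyl (2E)-3-[(1R)-3,3-dibromo-1-{[tert-butyl(dimethyl)silyl]oxy}propyl]-5-methylhexa-2,4-dienoate | CCOC(=O)/C=C(\C=C(C)C)[C@H](O[Si](C)(C)C(C)(C)C)CC(Br)Br | intermediate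
14 | ethyl (2Z)-2-[(2S,4S,6R)-4-bromo-6-{[tert-butyl(dimethyl)silyl]oxy}-2-chloro-3,3-dimethylcyclohexylidene]acetate | CC1(C)[C@@H](Br)C[C@@H](O[Si](C)(C)C(C)(C)C)/C(=C/C(=O)OCC)[C@@H]1Cl | intermediate
15 | ethyl (2Z)-2-[(2S,4S,6R)-4-bromo-2-chloro-6-hydroxy-3,3-dimethylcyclohexylidene]acetate | CC1(C)[C@@H](Br)C[C@@H](O)/C(=C/C(=O)OCC)[C@@H]1Cl | intermediate
16 | ethyl (2Z)-2-[(2S,4S,6S)-4-bromo-2,6-dichloro-3,3-dimethylcyclohexylidene]acetate | CC1(C)[C@@H](Br)C[C@H](Cl)/C(=C/C(=O)OCC)[C@@H]1Cl | intermediate
17 | (2Z)-2-[(2S,4S,6S)-4-bromo-2,6-dichloro-3,3-dimethylcyclohexylidene]ethan-1-ol | CC1(C)[C@@H](Br)C[C@H](Cl)/C(=C/CO)[C@@H]1Cl | intermediate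
18 | (2S,3Z,4S,6S)-6-bromo-3-(2-bromoethylidene)-2,4-dichloro-1,1-dimethylcyclohexane | CC1(C)[C@@H](Br)C[C@H](Cl)/C(=C/CBr)[C@@H]1Cl | target

Total step count: 12. Longest linear sequence: 12 steps.

**Steps most likely to fail**

Step 8 (proposed new method). The chlorine-return half of the cycle may fail: bromine instead of chlorine may be delivered to the allyl radical, chlorine may go to the exocyclic end, or activation of the geminal dibromide may be so slow that the open-chain radical is reduced or couples. The fallback uses known chemistry and separates ring closure from chlorination. It sets out from 13: reductive radical cyclisation with (Me3Si)3SiH (1.05 equiv, slow addition) and AIBN in benzene at 80 °C should form the same ring bond and quench the allyl radical with hydrogen at the carbon next to the ester, giving ethyl 2-[(4S,6R)-4-bromo-6-{[tert-butyl(dimethyl)silyl]oxy}-3,3-dimethylcyclohex-1-en-1-yl]acetate F1. Selenium-catalysed ene-type allylic chlorination of the trisubstituted ring alkene (N-chlorosuccinimide, PhSeCl cat., CH2Cl2), a known outcome for β,γ-unsaturated esters, should then place chlorine on the ring CH and move the double bond into conjugation with the ester, which returns to the route at 14.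

Step 10. Substitution with inversion may be slow, because chloride has to enter along an axial path beside the axial C–Cl bond; elimination to a ring diene or chloride return with retention would then compete. The fallback moves the substitution in front of the ring closure. It sets out from 13: HF·pyridine should give ethyl (2E)-3-[(1R)-3,3-dibromo-1-hydroxypropyl]-5-methylhexa-2,4-dienoate F2, and PPh3/N-chlorosuccinimide should invert this unhindered open-chain carbinol to ethyl (2E)-3-[(1S)-3,3-dibromo-1-chloropropyl]-5-methylhexa-2,4-dienoate F3. The ring is then closed as in step 8, but with CuCl (1.2 equiv)/TPMA and no ammonium chloride, to limit chloride exchange at the open-chain allylic chloride; this returns to the route at 16. Control at the CHBr carbon then rests on chlorine taking an axial site in the chair, so the diastereomers may need separation.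

Step 7. Free bromine or HBr may add to the electron-rich C(CH3)2=CH end of the diene or isomerise it while the aldehyde is being converted. The fallback installs the geminal dibromide before the diene exists. It sets out from 9: the same acetal hydrolysis should give ethyl (2Z,4R)-4-{[tert-butyl(dimethyl)silyl]oxy}-6-oxo-3-{[(trifluoromethyl)sulfonyl]oxy}hex-2-enoate F4, and P(OPh)3/Br2/Et3N should convert it to ethyl (2Z,4R)-6,6-dibromo-4-{[tert-butyl(dimethyl)silyl]oxy}-3-{[(trifluoromethyl)sulfonyl]oxy}hex-2-enoate F5. Suzuki coupling with 10 (Pd(PPh3)4, K3PO4), in which zerovalent palladium should insert into the alkenyl triflate far faster than into the unactivated alkyl bromide, returns to the route at 13.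

**Further compounds**
F1 | step 8 | ethyl 2-[(4S,6R)-4-bromo-6-{[tert-butyl(dimethyl)silyl]oxy}-3,3-dimethylcyclohex-1-en-1-yl]acetate | CC1(C)[C@@H](Br)C[C@@H](O[Si](C)(C)C(C)(C)C)C(CC(=O)OCC)=C1
F2 | step 10 | ethyl (2E)-3-[(1R)-3,3-dibromo-1-hydroxypropyl]-5-methylhexa-2,4-dienoate | CCOC(=O)/C=C(\C=C(C)C)[C@H](O)CC(Br)Br
F3 | step 10 | ethyl (2E)-3-[(1S)-3,3-dibromo-1-chloropropyl]-5-methylhexa-2,4-dienoate | CCOC(=O)/C=C(\C=C(C)C)[C@@H](Cl)CC(Br)Br
F4 | step 7 | ethyl (2Z,4R)-4-{[tert-butyl(dimethyl)silyl]oxy}-6-oxo-3-{[(trifluoromethyl)sulfonyl]oxy}hex-2-enoate | CCOC(=O)/C=C(\OS(=O)(=O)C(F)(F)F)[C@H](O[Si](C)(C)C(C)(C)C)CC=O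
F5 | step 7 | ethyl (2Z,4R)-6,6-dibromo-4-{[tert-butyl(dimethyl)silyl]oxy}-3-{[(trifluoromethyl)sulfonyl]oxy}hex-2-enoate | CCOC(=O)/C=C(\OS(=O)(=O)C(F)(F)F)[C@H](O[Si](C)(C)C(C)(C)C)CC(Br)Br
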